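**Retrosynthetic overview**
- Last bond made: C(=O)–CH(Me) next to ring B. The target is cut into an (R)-2-pyranylpropanoic acid carrying ring A and the C2v-symmetric 2,6-diethyl-3,5-dimethylpyranone (ring B, complete); an enantioselective lateral C–H acylation of the latter breaks its symmetry and sets the S centre.
- The R centre is set one step earlier by enantioselective methylation of the ring A pyranylacetic acid enediolate.
- That acid comes from symmetric 2,3,5,6-tetramethylpyranone by two lateral lithiations: butylation (which breaks the symmetry), then carboxylation.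
- Tetramethylpyranone comes from 2,6-dimethyl-γ-pyrone by 3,5-dibromination and double methyl cross-coupling, so ring A is never built, only decorated.
- Ring order: ring A is present from the start; ring B is the only ring formed de novo (one-step polyphosphoric acid condensation, separate branch); the two rings are joined last.

Assumption: the sense of induction of the bis(oxazoline) ligand (step 7) is taken by analogy with α-aryl ketones (same priority order acyl > heteroaryl > methyl); if the first run shows the opposite sense, the antipodal ligand is used. For the chiral amine (step 5), the sense of induction is assigned from the first run.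

**Step 1**
Reactants: 1 2,6-dimethyl-4H-pyran-4-one
Product: 3 3,5-dibromo-2,6-dimethyl-4H-pyran-4-one, via monobromide 2 (not isolated)
Conditions: Br2 (2.2 equiv), AcOH, 60 °C; aq. NaHSO3/NaHCO3 work-up
Reagents that add atoms: bromine, BrBr
Why: Electrophilic substitution of the vinylogous ester occurs only at the two equivalent enol-ether-activated positions C3 and C5, so the dibromide forms via the monobromide and no stereocentre is created.

**Step 2**
Reactants: 3 3,5-dibromo-2,6-dimethyl-4H-pyran-4-one
Product: 5 2,3,5,6-tetramethyl-4H-pyran-4-one, via bromotrimethylpyranone 4 (not isolated)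
Conditions: trimethylboroxine (1.5 equiv), Pd(dppf)Cl2 (5 mol %), K2CO3 (4 equiv), 1,4-dioxane/H2O 10:1, 100 °C
Reagents that add atoms: trimethylboroxine, CB1OB(C)OB(C)O1
Why: Double Suzuki–Miyaura methylation works because zerovalent palladium inserts readily into the C(sp2)–Br bonds of this α-bromo-enone-type pyranone and a methyl group cannot undergo β-hydride elimination; no stereocentre is created.

**Step 3**
Reactants: 5 2,3,5,6-tetramethyl-4H-pyran-4-one
Product: 7 2,3,5-trimethyl-6-pentyl-4H-pyran-4-one, via lithium dienolate 6 (not isolated)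
Conditions: LiN(i-Pr)2 (1.0 equiv), THF, −78 °C; n-BuI (1.1 equiv), DMPU, −78 → 0 °C; 5 used in 1.3-fold excess and recovered
Reagents that add atoms: 1-iodobutane, CCCCI; lithium diisopropylamide, [Li+].CC(C)[N-]C(C)C (lithium of 6 only)
Why: Lateral (vinylogous) deprotonation of one of the two homotopic 2/6-methyl groups gives the exocyclic dienolate, which is C-alkylated by the primary iodide with re-aromatisation (vinylogous enolate alkylation), breaking the C2v symmetry of 5 without creating a stereocentre.

**Step 4**
Reactants: 7 2,3,5-trimethyl-6-pentyl-4H-pyran-4-one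
Product: 9 2-(3,5-dimethyl-4-oxo-6-pentyl-4H-pyran-2-yl)acetic acid, via lithium dienolate 8 (not isolated)
Conditions: LiN(i-Pr)2 (1.05 equiv), THF, −78 °C, 20 min; cannulated into CO2-saturated THF, −78 °C; 1 M HCl
Reagents that add atoms: carbon dioxide, O=C=O; lithium diisopropylamide, [Li+].CC(C)[N-]C(C)C (lithium of 8 only)
Why: Kinetic lateral lithiation takes the primary C–H of the remaining 2-methyl group in preference to the secondary α-CH2 of the pentyl chain (as in kinetic enolisation of methyl alkyl ketones), and carboxylation of the vinylogous enolate by inverse addition into excess CO2 prevents the more acidic product from quenching unreacted 8; no stereocentre is created.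

**Step 5**
Reactants: 9 2-(3,5-dimethyl-4-oxo-6-pentyl-4H-pyran-2-yl)acetic acid
Product: 11 (R)-2-(3,5-dimethyl-4-oxo-6-pentyl-4H-pyran-2-yl)propanoic acid, via dilithium enediolate 10 (not isolated)
Conditions: C2-symmetric N1,N3-bis[1-phenyl-2-(piperidin-1-yl)ethyl]propane-1,3-diamine (1.05 equiv, whichever enantiomer leads to the (R)-acid), n-BuLi (4.0 equiv), THF, 0 °C; 9, −78 → 0 °C; MeI (1.5 equiv), −78 °C; 1 M HCl (amine recovered by acid–base extraction)
Reagents that add atoms: iodomethane, CI; n-butyllithium, [Li]CCCC (lithium of 10 only)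
Why: Enantioselective enediolate alkylation with a chiral lithium amide as traceless auxiliary (known for arylacetic acids) applies because the C2-symmetric dilithium amide forms a mixed aggregate with 10 and shields one face, so iodomethane creates the R centre, and the resulting carboxylate cannot be deprotonated again, which protects the new centre.

**Step 6**
Reactants: 12 pentan-3-one; 13 propanoic anhydride
Product: 16 2,6-diethyl-3,5-dimethyl-4H-pyran-4-one, via diketone 14 (not isolated), via triketone 15 (not isolated)
Conditions: polyphosphoric acid, 95 °C, 4 h; ice, aq. NaOH, extraction, distillation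
Reagents that add atoms: none
Why: Classical polyphosphoric-acid-mediated double C-acylation of the ketone at both α-positions followed by cyclodehydration of the 1,3,5-triketone gives the symmetric 4-pyranone; no stereocentre is created.

**Step 7**
Reactants: 11 (R)-2-(3,5-dimethyl-4-oxo-6-pentyl-4H-pyran-2-yl)propanoic acid; 16 2,6-diethyl-3,5-dimethyl-4H-pyran-4-one
Product: 18 (2R,4S)-2-(3,5-dimethyl-4-oxo-6-pentyl-4H-pyran-2-yl)-4-(6-ethyl-3,5-dimethyl-4-oxo-4H-pyran-2-yl)pentan-3-one, via mixed anhydride 17 (not isolated)
Conditions: (MeOCO)2O (2.0 equiv), 2,6-lutidine (0.5 equiv), i-PrOAc, 0 °C → rt; then 16 (5 equiv, excess recovered), NiBr2(dme) (10 mol %), (S,S)-Ph-BOX (12 mol %), Ir[dF(CF3)ppy]2(dtbbpy)PF6 (2 mol %), LiBr (20 mol %), blue LEDs, 10 °C; base-free work-up, chromatography on pH 7 buffered silica at 0 °C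
Reagents that add atoms: dimethyl dicarbonate, COC(=O)OC(=O)OC (methoxycarbonyl group of 17 only; none of its atoms remain in 18)
Why: Proposed new method: desymmetrising enantioselective lateral C(sp3)–H acylation, in which photoexcited iridium oxidises bromide to a bromine atom that abstracts one of the four equivalent, weak vinylogous α-keto CH2 hydrogens of C2v-symmetric 16, the planar radical is captured by the chiral bis(oxazoline) acyl–nickel species formed by oxidative addition of zerovalent nickel into 17, and reductive elimination from trivalent nickel forms the C–C bond and sets the S centre under catalyst control while the R centre of the acyl partner is untouched because no enolate is generated; the closest known reaction type is the nickel/photoredox asymmetric benzylic C–H acylation of alkylarenes with in-situ-activated carboxylic acids (related to the enantioconvergent reductive acyl cross-coupling of secondary benzylic chlorides).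

**Compound list**
1 | 2,6-dimethyl-4H-pyran-4-one | Cc1cc(=O)cc(C)o1 | starting material
2 | 3-bromo-2,6-dimethyl-4H-pyran-4-one | Cc1cc(=O)c(Br)c(C)o1 | intermediate
3 | 3,5-dibromo-2,6-dimethyl-4H-pyran-4-one | Cc1oc(C)c(Br)c(=O)c1Br | intermediate
4 | 3-bromo-2,5,6-trimethyl-4H-pyran-4-one | Cc1oc(C)c(Br)c(=O)c1C | intermediate
5 | 2,3,5,6-tetramethyl-4H-pyran-4-one | Cc1oc(C)c(C)c(=O)c1C | intermediate
6 | lithium 3,5,6-trimethyl-2-methylidene-2H-pyran-4-olate | [Li+].[O-]C1=C(C)C(=C)OC(C)=C1C | intermediate
7 | 2,3,5-trimethyl-6-pentyl-4H-pyran-4-one | CCCCCc1oc(C)c(C)c(=O)c1C | intermediate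
8 | lithium 3,5-dimethyl-2-methylidene-6-pentyl-2H-pyran-4-olate | [Li+].[O-]C1=C(C)C(=C)OC(CCCCC)=C1C | intermediate
9 | 2-(3,5-dimethyl-4-oxo-6-pentyl-4H-pyran-2-yl)acetic acid | CCCCCc1oc(CC(=O)O)c(C)c(=O)c1C | intermediate
10 | dilithium 2-(3,5-dimethyl-4-oxo-6-pentyl-4H-pyran-2-yl)ethene-1,1-bis(olate) | [Li+].[Li+].[O-]C([O-])=Cc1oc(CCCCC)c(C)c(=O)c1C | intermediate
11 | (R)-2-(3,5-dimethyl-4-oxo-6-pentyl-4H-pyran-2-yl)propanoic acid | CCCCCc1oc([C@@H](C)C(=O)O)c(C)c(=O)c1C | intermediate
12 | pentan-3-one | CCC(=O)CC | starting material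
13 | propanoic anhydride | CCC(=O)OC(=O)CC | starting material
14 | 4-methylheptane-3,5-dione | CCC(=O)C(C)C(=O)CC | intermediate
15 | 4,6-dimethylnonane-3,5,7-trione | CCC(=O)C(C)C(=O)C(C)C(=O)CC | intermediate
16 | 2,6-diethyl-3,5-dimethyl-4H-pyran-4-one | CCc1oc(CC)c(C)c(=O)c1C | intermediate
17 | methoxycarbonyl (R)-2-(3,5-dimethyl-4-oxo-6-pentyl-4H-pyran-2-yl)propanoate (mixed carbonic anhydride) | CCCCCc1oc([C@@H](C)C(=O)OC(=O)OC)c(C)c(=O)c1C | intermediate
18 | (2R,4S)-2-(3,5-dimethyl-4-oxo-6-pentyl-4H-pyran-2-yl)-4-(6-ethyl-3,5-dimethyl-4-oxo-4H-pyran-2-yl)pentan-3-one | CCCCCc1oc([C@@H](C)C(=O)[C@@H](C)c2oc(CC)c(C)c(=O)c2C)c(C)c(=O)c1C | target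

**Step count and risks**
Total step count: 7. Longest linear sequence: 6 (steps 1, 2, 3, 4, 5, 7); step 6 is a one-step side branch.

Both α-centres of 18 are epimerisable, so 18 is kept cold and away from base. Because the two centres are set independently, the minor enantiomer of 18 arises only when both controllers err. Removing the (2R,4R)/(2S,4S) diastereomers by chromatography therefore raises the ee of 18 above that of 11.

The three steps most likely to fail:

Step 7 (key C–H acylation). Risks: hydrogen abstraction at the other lateral CH2 groups, decarbonylation of the α-branched acyl–nickel species, and erosion of the R centre through ketene formation from 17. The fallback sets out from 16 and 11 and comes back at 18. It replaces photochemical C–H abstraction by pre-functionalisation and a base-free reductive coupling. 16 is lithiated with LiN(i-Pr)2 to lithium 6-ethyl-2-ethylidene-3,5-dimethyl-2H-pyran-4-olate F1, which is added inversely to hexachloroethane to give racemic 2-(1-chloroethyl)-6-ethyl-3,5-dimethyl-4H-pyran-4-one F2. 11 is converted under neutral conditions with 1-chloro-N,N,2-trimethylprop-1-en-1-amine into (R)-2-(3,5-dimethyl-4-oxo-6-pentyl-4H-pyran-2-yl)propanoyl chloride F3. F2 and F3 are then joined by enantioconvergent nickel-catalysed reductive acyl cross-coupling (NiCl2(dme), (S,S)-Ph-BOX, manganese powder, 2,6-dimethylbenzoic acid, DMA/THF, 20 °C) to give 18.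

Step 5 (asymmetric methylation). Risks: lower enantioselectivity for this extended enediolate than for simple arylacetic acids, attack of n-BuLi on the pyranone, and a further lateral deprotonation by the excess amide. The fallback sets out from 9 and comes back at 11. It uses a covalent auxiliary and only one equivalent of base. 9 is activated with pivaloyl chloride/Et3N as 2-(3,5-dimethyl-4-oxo-6-pentyl-4H-pyran-2-yl)acetic pivalic anhydride F4. F4 acylates (R)-4-benzyloxazolidin-2-one (LiCl, Et3N, THF) to give (R)-4-benzyl-3-[2-(3,5-dimethyl-4-oxo-6-pentyl-4H-pyran-2-yl)acetyl]oxazolidin-2-one F5. NaN(SiMe3)2 (1.05 equiv, THF, −78 °C) gives the sodium (Z)-enolate of F5 F6. MeI methylates F6 on the face away from the benzyl group to give (R)-4-benzyl-3-[(R)-2-(3,5-dimethyl-4-oxo-6-pentyl-4H-pyran-2-yl)propanoyl]oxazolidin-2-one F7, and the minor diastereomer is removed by chromatography. LiOH/H2O2 (THF/H2O, 0 °C), then Na2SO3 and acidification, gives 11 and returns the auxiliary.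

Step 4 (regioselective lithiation and carboxylation). Risk: competing deprotonation at the pentyl α-CH2, which would give a regioisomeric acid that is hard to separate. The fallback sets out from 5 and comes back at 9. It fixes the regiochemistry by dianion reactivity and reverses the order of events. Symmetric 5 is lithiated to 6 (2.1 equiv LiN(i-Pr)2) and C-acylated with di-tert-butyl dicarbonate to give tert-butyl 2-(3,5,6-trimethyl-4-oxo-4H-pyran-2-yl)acetate F8. LiN(i-Pr)2 (2.2 equiv, THF, −78 °C) converts F8 into dilithium 2-(2-tert-butoxy-2-oxidoethenyl)-3,5-dimethyl-6-methylidene-6H-pyran-4-olate F9. 1-Iodobutane (1.0 equiv) alkylates F9 only at the more basic, later-formed lateral carbon to give tert-butyl 2-(3,5-dimethyl-4-oxo-6-pentyl-4H-pyran-2-yl)acetate F10. CF3CO2H in CH2Cl2 cleaves the ester to 9.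

**Further compounds**
F1 | step 7 | lithium 6-ethyl-2-ethylidene-3,5-dimethyl-2H-pyran-4-olate | [Li+].[O-]C1=C(C)C(=CC)OC(CC)=C1C
F2 | step 7 | racemic 2-(1-chloroethyl)-6-ethyl-3,5-dimethyl-4H-pyran-4-one | CCc1oc(C(C)Cl)c(C)c(=O)c1C
F3 | step 7 | (R)-2-(3,5-dimethyl-4-oxo-6-pentyl-4H-pyran-2-yl)propanoyl chloride | CCCCCc1oc([C@@H](C)C(Cl)=O)c(C)c(=O)c1C
F4 | step 5 | 2-(3,5-dimethyl-4-oxo-6-pentyl-4H-pyran-2-yl)acetic pivalic anhydride | CCCCCc1oc(CC(=O)OC(=O)C(C)(C)C)c(C)c(=O)c1C
F5 | step 5 | (R)-4-benzyl-3-[2-(3,5-dimethyl-4-oxo-6-pentyl-4H-pyran-2-yl)acetyl]oxazolidin-2-one | CCCCCc1oc(CC(=O)N2[C@H](Cc3ccccc3)COC2=O)c(C)c(=O)c1C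
F6 | step 5 | sodium (Z)-enolate of F5 | [Na+].[O-]/C(=C\c1oc(CCCCC)c(C)c(=O)c1C)N1[C@H](Cc2ccccc2)COC1=O
F7 | step 5 | (R)-4-benzyl-3-[(R)-2-(3,5-dimethyl-4-oxo-6-pentyl-4H-pyran-2-yl)propanoyl]oxazolidin-2-one | CCCCCc1oc([C@@H](C)C(=O)N2[C@H](Cc3ccccc3)COC2=O)c(C)c(=O)c1C
F8 | step 4 | tert-butyl 2-(3,5,6-trimethyl-4-oxo-4H-pyran-2-yl)acetate | Cc1oc(CC(=O)OC(C)(C)C)c(C)c(=O)c1C
F9 | step 4 | dilithium 2-(2-tert-butoxy-2-oxidoethenyl)-3,5-dimethyl-6-methylidene-6H-pyran-4-olate | [Li+].[Li+].[O-]C(OC(C)(C)C)=CC1=C(C)C([O-])=C(C)C(=C)O1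
F10 | step 4 | tert-butyl 2-(3,5-dimethyl-4-oxo-6-pentyl-4H-pyran-2-yl)acetate | CCCCCc1oc(CC(=O)OC(C)(C)C)c(C)c(=O)c1C
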